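## Retrosynthetic overview

1. The target is reached by esterification, desilylation and acetylation of a nine-membered carboxylic acid, which a retro-[3,3] step (ester-enolate Claisen ring contraction) traces back to a 13-membered (2E,6E,10E)-trienolide that already holds every carbon.
2. Key disconnection: the lactone C1(=O)–O–C12 bond, closed by macrolactonization of an open-chain hydroxy acid; the C12–O stereocentre is the only one set by a reagent and is relayed to C4a and C11a.
3. The seco acid is cut at C5–C4a (B-alkyl Suzuki–Miyaura) into the 9-BBN adduct of a geranate-derived triene ester and a (E)-vinyl iodide carbinol.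
4. The vinyl iodide carbinol comes from a catalytic asymmetric three-component iodo-aldol reaction of a propiolate ester, Me3SiI and a γ-silyloxy enal made by cross-metathesis.
5. Ring order: the 13-membered lactone first (C–O bond), then the nine-membered carbocycle by ring contraction; no other ring is made.

Assumption: all starting materials and reagents named are commercial; atom labels follow xenicane numbering (C1 ester carbon, C11a and C4a ring stereocentres, C11 exo-methylene carbon with C19 its CH2, C7=C8 ring alkene, C4 side-chain carbon on C4a, C3 its CH2O carbon, C12 to C15 the diene chain up to the carbinol carbon).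

## Route

Step 1
Reactants: 1 2-methylbut-3-en-2-ol; 2 (2E)-but-2-enal (crotonaldehyde)
Product: 3 (2E)-4-hydroxy-4-methylpent-2-enal
Conditions: 2 (3 equiv), second-generation Hoveyda–Grubbs catalyst RuCl2(H2IMes)(=CH-C6H4-2-OiPr) (2 mol %), CH2Cl2, 40 °C
Reagents that add atoms: none
Why: Olefin cross-metathesis between a tertiary allylic alcohol that does not homodimerise and an enal gives the thermodynamically favoured (E)-enal with loss of propene.

Step 2
Reactants: 3 (2E)-4-hydroxy-4-methylpent-2-enal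
Product: 4 (2E)-4-methyl-4-[(triethylsilyl)oxy]pent-2-enal
Conditions: Et3SiOTf, 2,6-lutidine, CH2Cl2, −78 °C
Reagents that add atoms: triethylsilyl trifluoromethanesulfonate, CC[Si](CC)(CC)OS(=O)(=O)C(F)(F)F
Why: Silyl triflate silylation protects the hindered tertiary alcohol, and the enal has no γ-hydrogen, so no silyl dienol ether can form.

Step 3
Reactants: 4 (2E)-4-methyl-4-[(triethylsilyl)oxy]pent-2-enal; 5 methyl prop-2-ynoate (methyl propiolate)
Product: 8 methyl (2Z)-2-[(1S,2E)-1-hydroxy-4-methyl-4-[(triethylsilyl)oxy]pent-2-en-1-yl]-3-iodoprop-2-enoate, via silyl iodoallenolate 6 (not isolated), via O-trimethylsilyl aldol ether 7 (not isolated)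
Conditions: 5 (2 equiv), Me3SiI (2 equiv), oxazaborolidinium catalyst [1-(2-methylphenyl)-3,3-diphenyltetrahydro-1H,3H-pyrrolo[1,2-c][1,3,2]oxazaborole protonated with HN(SO2CF3)2, 20 mol %, the antipode that gives 12S], CH2Cl2, −78 °C; then 1 M HCl, THF, 0 °C
Reagents that add atoms: iodotrimethylsilane, C[Si](C)(C)I (iodine in 8; the silyl group stays only in 6 and 7)
Why: Catalytic asymmetric three-component iodo-aldol (β-iodo Morita–Baylis–Hillman) reaction, in which Me3SiI adds to the propiolate to give allenolate 6, which attacks the aldehyde held on the chiral boron cation from its open face in a Mukaiyama aldol step to set C12 as S (checked by Mosher esters; the mirror-image catalyst is used if the facial sense is opposite), while −78 °C keeps the kinetic (Z)-iodoalkene with iodine cis to the ester.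

Step 4
Reactants: 8 methyl (2Z)-2-[(1S,2E)-1-hydroxy-4-methyl-4-[(triethylsilyl)oxy]pent-2-en-1-yl]-3-iodoprop-2-enoate
Product: 9 (2E,3S,4E)-2-(iodomethylidene)-6-methyl-6-[(triethylsilyl)oxy]hept-4-ene-1,3-diol
Conditions: iBu2AlH (3.5 equiv), CH2Cl2, −78 °C; aq. Rochelle salt
Reagents that add atoms: none
Why: Hydride (1,2-) reduction of the ester at low temperature leaves the vinyl iodide, the silyl ether and C12 untouched.

Step 5
Reactants: 9 (2E,3S,4E)-2-(iodomethylidene)-6-methyl-6-[(triethylsilyl)oxy]hept-4-ene-1,3-diol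
Product: 10 (1E,3S,4E)-2-{[tert-butyl(dimethyl)silyl]oxymethyl}-1-iodo-6-methyl-6-[(triethylsilyl)oxy]hepta-1,4-dien-3-ol
Conditions: tBuMe2SiCl (1.05 equiv), imidazole, CH2Cl2, 0 °C
Reagents that add atoms: tert-butyldimethylsilyl chloride, CC(C)(C)[Si](C)(C)Cl
Why: Silyl ether protection is selective for the primary allylic hydroxyl over the hindered secondary bis-allylic one on steric grounds.

Step 6
Reactants: 11 methyl (2E)-3,7-dimethylocta-2,6-dienoate (methyl geranate)
Product: 12 methyl (2E,6E)-3,7-dimethyl-8-oxoocta-2,6-dienoate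
Conditions: SeO2 (1.1 equiv), 95% EtOH, reflux
Reagents that add atoms: selenium dioxide, O=[Se]=O
Why: Riley allylic oxidation (ene reaction then [2,3]-sigmatropic shift) attacks only the electron-rich terminal trisubstituted alkene and oxidises its (E)-methyl group, the conjugated enoate alkene being inert.

Step 7
Reactants: 12 methyl (2E,6E)-3,7-dimethyl-8-oxoocta-2,6-dienoate
Product: 13 methyl (2E,6E)-3,7-dimethylnona-2,6,8-trienoate
Conditions: Ph3PCH3Br, KOtBu, THF, 0 °C; then 12, −78 → 0 °C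
Reagents that add atoms: methyltriphenylphosphonium bromide, C[P+](c1ccccc1)(c1ccccc1)c1ccccc1.[Br-]
Why: Wittig methylenation of the enal is much faster than attack of the unstabilised ylide on the ester at low temperature and does not touch the existing (E)-alkenes.

Step 8
Reactants: 13 methyl (2E,6E)-3,7-dimethylnona-2,6,8-trienoate; 10 (1E,3S,4E)-2-{[tert-butyl(dimethyl)silyl]oxymethyl}-1-iodo-6-methyl-6-[(triethylsilyl)oxy]hepta-1,4-dien-3-ol
Product: 15 methyl (2E,6E,10E,12S,13E)-11-{[tert-butyl(dimethyl)silyl]oxymethyl}-12-hydroxy-3,7,15-trimethyl-15-[(triethylsilyl)oxy]hexadeca-2,6,10,13-tetraenoate, via alkylborane 14 (not isolated)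
Conditions: 13, 9-BBN-H (1.2 equiv), THF, 0 → 25 °C; then 10, Pd(dppf)Cl2 (5 mol %), AsPh3 (10 mol %), Cs2CO3, DMF/THF/H2O, 25 °C
Reagents that add atoms: 9-borabicyclo[3.3.1]nonane, B1C2CCCC1CCC2 (boron stays only in 14; 15 keeps one hydrogen)
Why: Anti-Markovnikov hydroboration of the terminal vinyl group of the diene followed by B-alkyl Suzuki–Miyaura coupling, which retains the vinyl iodide geometry so that C5 ends cis to the CH2OSi group and trans to C12.

Step 9
Reactants: 15 methyl (2E,6E,10E,12S,13E)-11-{[tert-butyl(dimethyl)silyl]oxymethyl}-12-hydroxy-3,7,15-trimethyl-15-[(triethylsilyl)oxy]hexadeca-2,6,10,13-tetraenoate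
Product: 16 (2E,6E,10E,12S,13E)-11-{[tert-butyl(dimethyl)silyl]oxymethyl}-12-hydroxy-3,7,15-trimethyl-15-[(triethylsilyl)oxy]hexadeca-2,6,10,13-tetraenoic acid
Conditions: LiOH·H2O, THF/MeOH/H2O, 45 °C; then 1 M HCl to pH 4, 0 °C
Reagents that add atoms: lithium hydroxide, [Li+].[OH-]
Why: Saponification of the methyl ester is tolerated by both silyl ethers and the bis-allylic alcohol, and the cold, mild acidification avoids ionisation at C12 or C15.

Step 10
Reactants: 16 (2E,6E,10E,12S,13E)-11-{[tert-butyl(dimethyl)silyl]oxymethyl}-12-hydroxy-3,7,15-trimethyl-15-[(triethylsilyl)oxy]hexadeca-2,6,10,13-tetraenoic acid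
Product: 18 (3E,7E,11E,13S)-12-{[tert-butyl(dimethyl)silyl]oxymethyl}-4,8-dimethyl-13-{(1E)-3-methyl-3-[(triethylsilyl)oxy]but-1-en-1-yl}-1-oxacyclotrideca-3,7,11-trien-2-one, via mixed anhydride 17 (not isolated)
Conditions: 2-methyl-6-nitrobenzoic anhydride (1.5 equiv), 4-(dimethylamino)pyridine (0.3 equiv), Et3N (4 equiv), CH2Cl2, 25 °C, 16 added by syringe pump over 12 h (final 1 mM)
Reagents that add atoms: 2-methyl-6-nitrobenzoic anhydride, Cc1cccc([N+](=O)[O-])c1C(=O)OC(=O)c1c(C)cccc1[N+](=O)[O-] (its aroyl group stays only in 17)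
Why: Shiina macrolactonization forms the ring-closing C1–O bond by acyl transfer from the mixed anhydride to the C12 hydroxyl with retention at C12, the three (E)-alkenes pre-organising the 13-membered ring and room temperature keeping the 2E geometry.

Step 11
Reactants: 18 (3E,7E,11E,13S)-12-{[tert-butyl(dimethyl)silyl]oxymethyl}-4,8-dimethyl-13-{(1E)-3-methyl-3-[(triethylsilyl)oxy]but-1-en-1-yl}-1-oxacyclotrideca-3,7,11-trien-2-one
Product: 22 methyl (1R,2S,5E)-2-[(2Z,4E)-1-{[tert-butyl(dimethyl)silyl]oxy}-6-methyl-6-[(triethylsilyl)oxy]hepta-2,4-dien-2-yl]-5-methyl-9-methylidenecyclonon-5-ene-1-carboxylate, via silyl dienyl ketene acetal 19 (not isolated), via trimethylsilyl ester 20 (not isolated), via carboxylic acid 21 (not isolated)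
Conditions: LiN(iPr)2 (1.5 equiv), THF, −78 °C; Me3SiCl/Et3N (3 equiv), −78 → 25 °C; toluene, 80 °C; then MeOH, 0 °C; then Me3SiCHN2, toluene/MeOH, 0 °C
Reagents that add atoms: chlorotrimethylsilane, C[Si](C)(C)Cl (silicon stays only in 19 and 20); (trimethylsilyl)diazomethane, C[Si](C)(C)C=[N+]=[N-] (the ester methyl carbon)
Why: Proposed new method: a transannular vinylogous Ireland–Claisen ring contraction, in which LiN(iPr)2 removes a hydrogen from the C19 methyl group that lies syn to the carbonyl in the s-cis 2E-enoate (the usual kinetic γ-deprotonation of 3-methyl-2-enoates) and O-silylation gives the cross-conjugated ketene acetal 19 whose C1=C11a geometry (ring oxygen trans to C11) is fixed by that conformer; the [3,3] shift then joins C11a to C4a through a chair in which both tether ends (C5 and C11) and the C12 alkenyl group are equatorial, so the 12S C–O stereocentre is relayed into 4aS,11aR with trans substituents, the new C4=C12 alkene places the diene trans to C4a, and the former methyl group becomes the exo-methylene; the exothermic change from ketene acetal to silyl ester and the long forming bond of an early transition state let the (E)-cyclononene form before its full strain is felt, and a shift onto the side-chain alkene is blocked because C14 adjoins the quaternary silyloxy carbon; the closest known reactions are the Ireland–Claisen ring contraction of saturated macrolactone enolates to medium and large carbocycles and the acyclic Ireland–Claisen rearrangement of allyl 3-methylbut-2-enoates through their dienolates; methanol then frees acid 21, which Me3SiCHN2 methylates.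

Step 12
Reactants: 22 methyl (1R,2S,5E)-2-[(2Z,4E)-1-{[tert-butyl(dimethyl)silyl]oxy}-6-methyl-6-[(triethylsilyl)oxy]hepta-2,4-dien-2-yl]-5-methyl-9-methylidenecyclonon-5-ene-1-carboxylate
Product: 24 methyl (1R,2S,5E)-2-[(2Z,4E)-1-(acetyloxy)-6-hydroxy-6-methylhepta-2,4-dien-2-yl]-5-methyl-9-methylidenecyclonon-5-ene-1-carboxylate, via diol 23 (not isolated)
Conditions: Bu4NF (3 equiv), AcOH (3 equiv), THF, 0 → 25 °C; then Ac2O, pyridine, 0 °C
Reagents that add atoms: acetic anhydride, CC(=O)OC(C)=O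
Why: Fluoride desilylation buffered with acetic acid keeps the freed primary alcohol protonated so that it neither lactonises onto the ester nor epimerises C11a, and acetylation with Ac2O/pyridine without an acyl-transfer catalyst esterifies only the primary allylic hydroxyl and leaves the tertiary alcohol free.

## Compound list

1 | 2-methylbut-3-en-2-ol | C=CC(C)(C)O | starting material
2 | (2E)-but-2-enal (crotonaldehyde) | C/C=C/C=O | starting material
3 | (2E)-4-hydroxy-4-methylpent-2-enal | O=C/C=C/C(C)(C)O | intermediate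
4 | (2E)-4-methyl-4-[(triethylsilyl)oxy]pent-2-enal | O=C/C=C/C(C)(C)O[Si](CC)(CC)CC | intermediate
5 | methyl prop-2-ynoate (methyl propiolate) | C#CC(=O)OC | starting material
6 | 3-iodo-1-methoxy-1-[(trimethylsilyl)oxy]propa-1,2-diene (silyl iodoallenolate) | IC=C=C(OC)O[Si](C)(C)C | intermediate
7 | methyl (2Z)-3-iodo-2-[(1S,2E)-4-methyl-4-[(triethylsilyl)oxy]-1-[(trimethylsilyl)oxy]pent-2-en-1-yl]prop-2-enoate | I/C=C(\C(=O)OC)[C@@H](O[Si](C)(C)C)/C=C/C(C)(C)O[Si](CC)(CC)CC | intermediate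
8 | methyl (2Z)-2-[(1S,2E)-1-hydroxy-4-methyl-4-[(triethylsilyl)oxy]pent-2-en-1-yl]-3-iodoprop-2-enoate (iodine cis to the ester) | I/C=C(\C(=O)OC)[C@@H](O)/C=C/C(C)(C)O[Si](CC)(CC)CC | intermediate
9 | (2E,3S,4E)-2-(iodomethylidene)-6-methyl-6-[(triethylsilyl)oxy]hept-4-ene-1,3-diol (iodine cis to CH2OH) | I/C=C(\CO)[C@@H](O)/C=C/C(C)(C)O[Si](CC)(CC)CC | intermediate
10 | (1E,3S,4E)-2-{[tert-butyl(dimethyl)silyl]oxymethyl}-1-iodo-6-methyl-6-[(triethylsilyl)oxy]hepta-1,4-dien-3-ol (iodine cis to CH2OSi) | I/C=C(\CO[Si](C)(C)C(C)(C)C)[C@@H](O)/C=C/C(C)(C)O[Si](CC)(CC)CC | intermediate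
11 | methyl (2E)-3,7-dimethylocta-2,6-dienoate (methyl geranate) | COC(=O)/C=C(\C)CCC=C(C)C | starting material
12 | methyl (2E,6E)-3,7-dimethyl-8-oxoocta-2,6-dienoate | COC(=O)/C=C(\C)CC/C=C(\C)C=O | intermediate
13 | methyl (2E,6E)-3,7-dimethylnona-2,6,8-trienoate | COC(=O)/C=C(\C)CC/C=C(\C)C=C | intermediate
14 | methyl (2E,6E)-9-(9-borabicyclo[3.3.1]nonan-9-yl)-3,7-dimethylnona-2,6-dienoate | COC(=O)/C=C(\C)CC/C=C(\C)CCB1C2CCCC1CCC2 | intermediate
15 | methyl (2E,6E,10E,12S,13E)-11-{[tert-butyl(dimethyl)silyl]oxymethyl}-12-hydroxy-3,7,15-trimethyl-15-[(triethylsilyl)oxy]hexadeca-2,6,10,13-tetraenoate | COC(=O)/C=C(\C)CC/C=C(\C)CC/C=C(\CO[Si](C)(C)C(C)(C)C)[C@@H](O)/C=C/C(C)(C)O[Si](CC)(CC)CC | intermediate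
16 | (2E,6E,10E,12S,13E)-11-{[tert-butyl(dimethyl)silyl]oxymethyl}-12-hydroxy-3,7,15-trimethyl-15-[(triethylsilyl)oxy]hexadeca-2,6,10,13-tetraenoic acid | OC(=O)/C=C(\C)CC/C=C(\C)CC/C=C(\CO[Si](C)(C)C(C)(C)C)[C@@H](O)/C=C/C(C)(C)O[Si](CC)(CC)CC | intermediate
17 | mixed anhydride of 16 with 2-methyl-6-nitrobenzoic acid | Cc1cccc([N+](=O)[O-])c1C(=O)OC(=O)/C=C(\C)CC/C=C(\C)CC/C=C(\CO[Si](C)(C)C(C)(C)C)[C@@H](O)/C=C/C(C)(C)O[Si](CC)(CC)CC | intermediate
18 | (3E,7E,11E,13S)-12-{[tert-butyl(dimethyl)silyl]oxymethyl}-4,8-dimethyl-13-{(1E)-3-methyl-3-[(triethylsilyl)oxy]but-1-en-1-yl}-1-oxacyclotrideca-3,7,11-trien-2-one | O=C1/C=C(\C)CC/C=C(\C)CC/C=C(\CO[Si](C)(C)C(C)(C)C)[C@@H](O1)/C=C/C(C)(C)O[Si](CC)(CC)CC | intermediate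
19 | (2Z,7E,11E,13S)-12-{[tert-butyl(dimethyl)silyl]oxymethyl}-8-methyl-4-methylidene-13-{(1E)-3-methyl-3-[(triethylsilyl)oxy]but-1-en-1-yl}-2-[(trimethylsilyl)oxy]-1-oxacyclotrideca-2,7,11-triene | C1/C=C(\C)CC/C=C(\CO[Si](C)(C)C(C)(C)C)[C@H](/C=C/C(C)(C)O[Si](CC)(CC)CC)O/C(O[Si](C)(C)C)=C/C(=C)C1 | intermediate
20 | trimethylsilyl (1R,2S,5E)-2-[(2Z,4E)-1-{[tert-butyl(dimethyl)silyl]oxy}-6-methyl-6-[(triethylsilyl)oxy]hepta-2,4-dien-2-yl]-5-methyl-9-methylidenecyclonon-5-ene-1-carboxylate | C=C1CC/C=C(\C)CC[C@H](/C(=C/C=C/C(C)(C)O[Si](CC)(CC)CC)CO[Si](C)(C)C(C)(C)C)[C@H]1C(=O)O[Si](C)(C)C | intermediate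
21 | (1R,2S,5E)-2-[(2Z,4E)-1-{[tert-butyl(dimethyl)silyl]oxy}-6-methyl-6-[(triethylsilyl)oxy]hepta-2,4-dien-2-yl]-5-methyl-9-methylidenecyclonon-5-ene-1-carboxylic acid | C=C1CC/C=C(\C)CC[C@H](/C(=C/C=C/C(C)(C)O[Si](CC)(CC)CC)CO[Si](C)(C)C(C)(C)C)[C@H]1C(=O)O | intermediate
22 | methyl (1R,2S,5E)-2-[(2Z,4E)-1-{[tert-butyl(dimethyl)silyl]oxy}-6-methyl-6-[(triethylsilyl)oxy]hepta-2,4-dien-2-yl]-5-methyl-9-methylidenecyclonon-5-ene-1-carboxylate | C=C1CC/C=C(\C)CC[C@H](/C(=C/C=C/C(C)(C)O[Si](CC)(CC)CC)CO[Si](C)(C)C(C)(C)C)[C@H]1C(=O)OC | intermediate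
23 | methyl (1R,2S,5E)-2-[(2Z,4E)-1,6-dihydroxy-6-methylhepta-2,4-dien-2-yl]-5-methyl-9-methylidenecyclonon-5-ene-1-carboxylate | C=C1CC/C=C(\C)CC[C@H](/C(=C/C=C/C(C)(C)O)CO)[C@H]1C(=O)OC | intermediate
24 | methyl (1R,2S,5E)-2-[(2Z,4E)-1-(acetyloxy)-6-hydroxy-6-methylhepta-2,4-dien-2-yl]-5-methyl-9-methylidenecyclonon-5-ene-1-carboxylate | C=C1CC/C=C(\C)CC[C@H](/C(=C/C=C/C(C)(C)O)COC(C)=O)[C@H]1C(=O)OC | target

## Step count and risks

Total steps: 12. Longest linear sequence: 10 (steps 1 to 5, then 8 to 12).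

Step 3 (asymmetric three-component iodo-aldol). The γ-silyloxy enal is an untested substrate for this catalyst, so the enantiomeric excess, or tolerance of the tertiary allylic silyl ether to the Lewis acid, may be poor. The fallback sets out from 4 and 5 and comes back at 10. The three components are combined with MgI2 in CH2Cl2 at 0 °C without a chiral catalyst (achiral halo-aldol) to give the racemic iodo-aldol ester F1. Reduction with iBu2AlH and silylation with tBuMe2SiCl, as in steps 4 and 5, give the racemic diol F2 and the racemic silyl ether F3. Dess–Martin periodinane with NaHCO3 oxidises F3 to the cross-conjugated iodo dienone F4. Corey–Bakshi–Shibata reduction with catecholborane and (R)-1-methyl-3,3-diphenyltetrahydro-1H,3H-pyrrolo[1,2-c][1,3,2]oxazaborole (toluene, −78 °C) then gives 10, the α-branched iodoalkenyl group acting as the large substituent so that the S alcohol results.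

Step 10 (macrolactonization). Closing a 13-membered ring onto a hindered bis-allylic alcohol may give oligomers, and the acyl-transfer catalyst may isomerise the 2E-enoate. The fallback sets out from 13 and 10 and comes back at 18; it makes the ester bond between the fragments first and closes the ring at C5–C4a instead. Saponification of 13 (LiOH, THF/MeOH/H2O) gives the trienoic acid F5. Carbodiimide esterification of the C12 hydroxyl of 10 with F5 (N-(3-dimethylaminopropyl)-N′-ethylcarbodiimide hydrochloride, 4-(dimethylamino)pyridine, CH2Cl2) gives the iodo ester F6. Hydroboration of its terminal vinyl group with 9-BBN-H gives the alkylborane F7, which is not isolated. Intramolecular B-alkyl Suzuki–Miyaura coupling (Pd(dppf)Cl2, AsPh3, Cs2CO3, DMF/THF/H2O, 2 mM) closes the macrocycle to 18.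

Step 11 (the proposed new ring contraction). The reaction is untested, and it could fail in three ways:
- γ-deprotonation may be unselective;
- the rearrangement may pass through a boat and give the cis isomer;
- the strain of the (E)-cyclononene may divert the ketene acetal to other pathways.

The fallback uses known chemistry, sets out from 18 and comes back at 21. Kinetic deconjugation (LiN(iPr)2, THF/DMPU, −78 °C, then AcOH at −78 °C) gives the β,γ-unsaturated lactone F8. Soft α-enolisation with dicyclohexylboron trifluoromethanesulfonate and Et3N (CH2Cl2, −78 °C) gives the boron ketene acetal F9, which is not isolated. On warming to 25 °C it undergoes the classical ester-enolate Claisen ring contraction in its boron-enolate form, through a tighter chair, to the boryl ester F10, also not isolated. Work-up at pH 7 gives acid 21, which is methylated as in step 11.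

## Further compounds

F1 | step 3 | rac-methyl (2Z)-2-[(2E)-1-hydroxy-4-methyl-4-[(triethylsilyl)oxy]pent-2-en-1-yl]-3-iodoprop-2-enoate | I/C=C(\C(=O)OC)C(O)/C=C/C(C)(C)O[Si](CC)(CC)CC
F2 | step 3 | rac-(2E,4E)-2-(iodomethylidene)-6-methyl-6-[(triethylsilyl)oxy]hept-4-ene-1,3-diol | I/C=C(\CO)C(O)/C=C/C(C)(C)O[Si](CC)(CC)CC
F3 | step 3 | rac-(1E,4E)-2-{[tert-butyl(dimethyl)silyl]oxymethyl}-1-iodo-6-methyl-6-[(triethylsilyl)oxy]hepta-1,4-dien-3-ol | I/C=C(\CO[Si](C)(C)C(C)(C)C)C(O)/C=C/C(C)(C)O[Si](CC)(CC)CC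
F4 | step 3 | (1E,4E)-2-{[tert-butyl(dimethyl)silyl]oxymethyl}-1-iodo-6-methyl-6-[(triethylsilyl)oxy]hepta-1,4-dien-3-one | I/C=C(\CO[Si](C)(C)C(C)(C)C)C(=O)/C=C/C(C)(C)O[Si](CC)(CC)CC
F5 | step 10 | (2E,6E)-3,7-dimethylnona-2,6,8-trienoic acid | OC(=O)/C=C(\C)CC/C=C(\C)C=C
F6 | step 10 | (1E,3S,4E)-2-{[tert-butyl(dimethyl)silyl]oxymethyl}-1-iodo-6-methyl-6-[(triethylsilyl)oxy]hepta-1,4-dien-3-yl (2E,6E)-3,7-dimethylnona-2,6,8-trienoate | I/C=C(\CO[Si](C)(C)C(C)(C)C)[C@@H](OC(=O)/C=C(\C)CC/C=C(\C)C=C)/C=C/C(C)(C)O[Si](CC)(CC)CC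
F7 | step 10 | (1E,3S,4E)-2-{[tert-butyl(dimethyl)silyl]oxymethyl}-1-iodo-6-methyl-6-[(triethylsilyl)oxy]hepta-1,4-dien-3-yl (2E,6E)-9-(9-borabicyclo[3.3.1]nonan-9-yl)-3,7-dimethylnona-2,6-dienoate | I/C=C(\CO[Si](C)(C)C(C)(C)C)[C@@H](OC(=O)/C=C(\C)CC/C=C(\C)CCB1C2CCCC1CCC2)/C=C/C(C)(C)O[Si](CC)(CC)CC
F8 | step 11 | (7E,11E,13S)-12-{[tert-butyl(dimethyl)silyl]oxymethyl}-8-methyl-4-methylidene-13-{(1E)-3-methyl-3-[(triethylsilyl)oxy]but-1-en-1-yl}-1-oxacyclotrideca-7,11-dien-2-one | O=C1CC(=C)CC/C=C(\C)CC/C=C(\CO[Si](C)(C)C(C)(C)C)[C@@H](O1)/C=C/C(C)(C)O[Si](CC)(CC)CC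
F9 | step 11 | (2E,7E,11E,13S)-12-{[tert-butyl(dimethyl)silyl]oxymethyl}-2-[(dicyclohexylboranyl)oxy]-8-methyl-4-methylidene-13-{(1E)-3-methyl-3-[(triethylsilyl)oxy]but-1-en-1-yl}-1-oxacyclotrideca-2,7,11-triene | C1/C=C(\C)CC/C=C(\CO[Si](C)(C)C(C)(C)C)[C@H](/C=C/C(C)(C)O[Si](CC)(CC)CC)O/C(OB(C2CCCCC2)C2CCCCC2)=C/C(=C)C1
F10 | step 11 | dicyclohexylboranyl (1R,2S,5E)-2-[(2Z,4E)-1-{[tert-butyl(dimethyl)silyl]oxy}-6-methyl-6-[(triethylsilyl)oxy]hepta-2,4-dien-2-yl]-5-methyl-9-methylidenecyclonon-5-ene-1-carboxylate | C=C1CC/C=C(\C)CC[C@H](/C(=C/C=C/C(C)(C)O[Si](CC)(CC)CC)CO[Si](C)(C)C(C)(C)C)[C@H]1C(=O)OB(C1CCCCC1)C1CCCCC1
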